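**Plan**
Retrosynthesis: (1) the ester C–O bond between the C10 chain and C1 of (R)-malic acid; (2) in one stroke, the C3–C4 (CH2–CH2) bond and the O1–C2 (ring oxygen to quaternary carbon) bond of the 5-oxooxolane ring, which leaves an acetic acid unit and a 1,1-disubstituted alkene; (3) the bond between the side-chain CH and the decyl chain.
Enabling feature: the quaternary ring carbon C2 carries O, a ring CH2 and a carboxyl carbon. If that carboxyl carbon is carried as an arene carbon, C2 is the inner carbon of a styrene. The alkene CH2 and the acetic acid alpha-carbon (both donors) can then be joined through a radical, and the benzylic cation that follows takes the carboxyl oxygen.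
Temporary ring: the two vicinal carboxyl carbons are tied into a chromane (arene carbon C4a = carboxyl on the quaternary carbon; OCH2, C2 = carboxyl on the CH), which places the chain-bearing C3 next to the reacting C4.
Forward order: chain and C4 unit joined by copper-catalysed SN2′ allylation; chromane ring by Heck closure; oxolanone ring A by the key step; benzo ring burnt off with RuO4 (transient lactone ring B); ring B opened and oxidised; malate ester last.
Stereochemistry: the side-chain CH comes from the ligand-controlled SN2′ step, the quaternary carbon follows from it by anti attack on the chromanyl cation, and the malate centre comes from D-malic acid.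

Key step: step 5

Assumption: the enantiomer of the ferrocenyl diphosphine used in step 3 is the one that delivers (S)-7; both enantiomers are commercial, so the sense of induction can be matched.

Step 1
Reactants: 1 10-bromodecan-1-ol
Product: 2 [(10-bromodecyl)oxy]triisopropylsilane
Conditions: TIPSCl, imidazole, CH2Cl2, 0 °C to rt
Reagents that add atoms: triisopropylsilyl chloride CC(C)[Si](Cl)(C(C)C)C(C)C
Why: Imidazole-promoted silylation of a primary alcohol; the bulky TIPS ether is chosen because it must outlast a Grignard reagent, RuO4, aqueous NaOH and bleach.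

Step 2
Reactants: 3 2-bromophenol; 4 (E)-1,4-dibromobut-2-ene
Product: 5 1-bromo-2-{[(2E)-4-bromobut-2-en-1-yl]oxy}benzene
Conditions: K2CO3, 4 in excess (3 equiv), acetone, reflux
Reagents that add atoms: none
Why: Williamson ether synthesis; the excess of the symmetrical dibromide holds the reaction at mono-substitution, and direct SN2 attack keeps the E-alkene.

Step 3
Reactants: 2 [(10-bromodecyl)oxy]triisopropylsilane; 5 1-bromo-2-{[(2E)-4-bromobut-2-en-1-yl]oxy}benzene
Product: 7 (S)-1-bromo-2-({2-ethenyl-12-[(triisopropylsilyl)oxy]dodecyl}oxy)benzene, via Grignard reagent 6 (not isolated)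
Conditions: 2, Mg, Et2O, reflux; then added slowly to 5, CuBr·SMe2 (3 mol %), 1-[α-(dimethylamino)-2-(diphenylphosphino)benzyl]-2-(diphenylphosphino)ferrocene (Taniaphos, one enantiomer, 3.5 mol %), CH2Cl2, −75 °C
Reagents that add atoms: none
Why: Copper-catalysed asymmetric allylic alkylation (SN2′) of a gamma-oxygenated E-allyl bromide with a primary alkyl Grignard reagent, a known substrate class; the chiral diphosphine on monovalent copper selects one alkene face and sets the (S)-centre (the later CH–CO2H carbon), while the aryl bromide is inert at −75 °C.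

Step 4
Reactants: 7 (S)-1-bromo-2-({2-ethenyl-12-[(triisopropylsilyl)oxy]dodecyl}oxy)benzene
Product: 8 (S)-4-methylidene-3-{10-[(triisopropylsilyl)oxy]decyl}chromane
Conditions: Pd(OAc)2 (5 mol %), PPh3 (12 mol %), Ag2CO3 (1.1 equiv), MeCN, 80 °C
Reagents that add atoms: none
Why: Intramolecular Heck reaction; oxidative addition to zerovalent palladium, 6-exo-trig carbopalladation of the terminal alkene and elimination of the only beta-hydrogen (C4–H) give the exocyclic methylene, and Ag2CO3 removes the palladium hydride before it can re-add and move the alkene into the ring, so C3 is not touched.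

Step 5
Reactants: 8 (S)-4-methylidene-3-{10-[(triisopropylsilyl)oxy]decyl}chromane; 9 bromoacetic acid
Product: 10 (3R,4S)-3-{10-[(triisopropylsilyl)oxy]decyl}spiro[chromane-4,2'-oxolan]-5'-one (lactone oxygen trans to the C3 chain)
Conditions: fac-Ir(ppy)3 [tris(2-phenylpyridinato)iridium, 1 mol %], 9 (2 equiv), K2HPO4 (1.5 equiv), dry degassed MeCN, blue LED (450 nm), rt
Reagents that add atoms: none
Why: The photoexcited iridium complex gives one electron to 9, bromide leaves, and the carboxymethyl radical adds to the open CH2 end of the exocyclic styrene of 8 (new CH2–CH2 bond between two carbons that are both donors by nature) to give the tertiary benzylic C4 radical. Tetravalent iridium oxidises this radical, which the aryl ring and its ortho ring oxygen make electron-rich, to the benzylic cation, the catalyst returns to its resting state, the pendant CO2H closes on C4 (new O–C bond) and K2HPO4 takes up the HBr. The closest known reaction type is the radical-polar crossover carbolactonisation of alpha-substituted styrenes with alpha-halo acid derivatives, the mild redox-neutral relative of the Mn(OAc)3/acetic acid lactone annulation of alkenes. Ring A closes in the 5-exo-trig mode, because the C4=C4a bond of the quinoid form of the cation stays outside the new ring. The quaternary centre is controlled by C3: allylic strain with the in-plane side chain at C4 holds the long chain pseudo-axial on the half-chair, so the oxygen enters from the opposite face and ends trans to the chain, which with C4a and C2 read as the two carboxyl carbons is the (S,S) pair of the target. The step needs attack at the alkene terminus (secured by the 1,1-disubstituted styrene), oxidation of the adduct radical ahead of hydrogen abstraction or oligomerisation (secured by the aryl group and its ortho oxygen) and ring closure ahead of loss of the C3 proton (secured by the intramolecular five-ring capture and the weak, insoluble base).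

Step 6
Reactants: 10 (3R,4S)-3-{10-[(triisopropylsilyl)oxy]decyl}spiro[chromane-4,2'-oxolan]-5'-one
Product: 11 (5S,9R)-9-{10-[(triisopropylsilyl)oxy]decyl}-1,7-dioxaspiro[4.4]nonane-2,6-dione
Conditions: RuCl3·xH2O (5 mol %), NaIO4 (excess), EtOAc/MeCN/H2O, rt
Reagents that add atoms: sodium periodate [Na+].[O-]I(=O)(=O)=O; water O
Why: RuO4 degradation of an electron-rich arene to a carboxylic acid; the benzo ring is burnt down to the carbon attached to C4, the oxygen-bearing arene carbon is lost as CO2, and the freed CH2OH closes on the new acid to gamma-lactone ring B, while any material oxidised further at that CH2 is already diacid 14 and passes step 7 unchanged, and no stereocentre is touched.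

Step 7
Reactants: 11 (5S,9R)-9-{10-[(triisopropylsilyl)oxy]decyl}-1,7-dioxaspiro[4.4]nonane-2,6-dione
Product: 14 (S)-2-{(S)-1-carboxy-11-[(triisopropylsilyl)oxy]undecyl}-5-oxooxolane-2-carboxylic acid, via disodium dihydroxy dicarboxylate 12 (not isolated), via trisodium hydroxy tricarboxylate 13 (not isolated)
Conditions: NaOH (aq), MeCN/H2O, 0 °C to rt; then TEMPO (cat.), NaBr (cat.), NaOCl, pH 10, 0 °C; then HCl to pH 1, rt
Reagents that add atoms: sodium hydroxide [Na+].[OH-]; water O
Why: Saponification opens both lactones so that the CH2OH cannot hide as a lactone, the TEMPO/NaOCl oxidation takes the only primary alcohol to the carboxylate and leaves the tertiary alcohol alone, and acidification recloses only five-membered ring A (the alternative would be a beta-lactone); C9 of 11 is not alpha to a carbonyl and the carboxylate salts do not enolise, so both centres hold.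

Step 8
Reactants: 14 (S)-2-{(S)-1-carboxy-11-[(triisopropylsilyl)oxy]undecyl}-5-oxooxolane-2-carboxylic acid
Product: 15 (S)-2-[(S)-1-carboxy-11-hydroxyundecyl]-5-oxooxolane-2-carboxylic acid
Conditions: HF (48 % aq), MeCN, rt
Reagents that add atoms: none
Why: Fluoride-driven cleavage of a silyl ether in acidic medium, which leaves the lactone, the acids and the base-sensitive beta-acyloxy acid motif alone.

Step 9
Reactants: 16 (R)-malic acid (D-malic acid)
Product: 17 (R)-2,5-dioxooxolan-3-yl trifluoroacetate
Conditions: (CF3CO)2O (neat), 0 °C to rt; volatiles removed in vacuo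
Reagents that add atoms: trifluoroacetic anhydride O=C(OC(=O)C(F)(F)F)C(F)(F)F
Why: Known one-pot O-trifluoroacetylation and cyclodehydration of malic acid; the stereocentre comes from the chiral pool and takes no part in the reaction.

Step 10
Reactants: 15 (S)-2-[(S)-1-carboxy-11-hydroxyundecyl]-5-oxooxolane-2-carboxylic acid; 17 (R)-2,5-dioxooxolan-3-yl trifluoroacetate
Product: 19 (S)-2-[(S)-1-carboxy-11-{[(R)-3-carboxy-2-hydroxypropanoyl]oxy}undecyl]-5-oxooxolane-2-carboxylic acid (target), via O-trifluoroacetyl ester 18 (not isolated)
Conditions: 17 (2.5 equiv), THF, rt; then H2O, rt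
Reagents that add atoms: none
Why: Regioselective alcoholysis of an alpha-acyloxy succinic anhydride; the primary alcohol attacks the carbonyl next to the electron-withdrawing trifluoroacetoxy group, which gives the 1-ester with the 4-acid free, the carboxyl groups of 15 are much poorer nucleophiles without base, the trifluoroacetate blocks a second acylation, and water then cleaves it.

**Compound list**
1 | 10-bromodecan-1-ol | OCCCCCCCCCCBr | starting material
2 | [(10-bromodecyl)oxy]triisopropylsilane | CC(C)[Si](OCCCCCCCCCCBr)(C(C)C)C(C)C | intermediate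
3 | 2-bromophenol | Oc1ccccc1Br | starting material
4 | (E)-1,4-dibromobut-2-ene | BrC/C=C/CBr | starting material
5 | 1-bromo-2-{[(2E)-4-bromobut-2-en-1-yl]oxy}benzene | BrC/C=C/COc1ccccc1Br | intermediate
6 | {10-[(triisopropylsilyl)oxy]decyl}magnesium bromide | CC(C)[Si](OCCCCCCCCCC[Mg]Br)(C(C)C)C(C)C | intermediate
7 | (S)-1-bromo-2-({2-ethenyl-12-[(triisopropylsilyl)oxy]dodecyl}oxy)benzene | CC(C)[Si](OCCCCCCCCCC[C@H](COc1ccccc1Br)C=C)(C(C)C)C(C)C | intermediate
8 | (S)-4-methylidene-3-{10-[(triisopropylsilyl)oxy]decyl}chromane | CC(C)[Si](OCCCCCCCCCC[C@@H]1COc2ccccc2C1=C)(C(C)C)C(C)C | intermediate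
9 | bromoacetic acid | OC(=O)CBr | starting material
10 | (3R,4S)-3-{10-[(triisopropylsilyl)oxy]decyl}spiro[chromane-4,2'-oxolan]-5'-one | CC(C)[Si](OCCCCCCCCCC[C@@H]1COc2ccccc2[C@]13CCC(=O)O3)(C(C)C)C(C)C | intermediate
11 | (5S,9R)-9-{10-[(triisopropylsilyl)oxy]decyl}-1,7-dioxaspiro[4.4]nonane-2,6-dione | CC(C)[Si](OCCCCCCCCCC[C@@H]1COC(=O)[C@]12CCC(=O)O2)(C(C)C)C(C)C | intermediate
12 | disodium (S)-2-hydroxy-2-{(R)-1-hydroxy-12-[(triisopropylsilyl)oxy]dodecan-2-yl}pentanedioate | CC(C)[Si](OCCCCCCCCCC[C@H](CO)[C@](O)(C(=O)[O-])CCC(=O)[O-])(C(C)C)C(C)C.[Na+].[Na+] | intermediate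
13 | trisodium (3S,4S)-3-hydroxy-14-[(triisopropylsilyl)oxy]tetradecane-1,3,4-tricarboxylate | CC(C)[Si](OCCCCCCCCCC[C@H](C(=O)[O-])[C@](O)(C(=O)[O-])CCC(=O)[O-])(C(C)C)C(C)C.[Na+].[Na+].[Na+] | intermediate
14 | (S)-2-{(S)-1-carboxy-11-[(triisopropylsilyl)oxy]undecyl}-5-oxooxolane-2-carboxylic acid | CC(C)[Si](OCCCCCCCCCC[C@H](C(=O)O)[C@]1(C(=O)O)CCC(=O)O1)(C(C)C)C(C)C | intermediate
15 | (S)-2-[(S)-1-carboxy-11-hydroxyundecyl]-5-oxooxolane-2-carboxylic acid | OCCCCCCCCCC[C@H](C(=O)O)[C@]1(C(=O)O)CCC(=O)O1 | intermediate
16 | (R)-malic acid | O=C(O)C[C@@H](O)C(=O)O | starting material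
17 | (R)-2,5-dioxooxolan-3-yl trifluoroacetate | O=C1C[C@@H](OC(=O)C(F)(F)F)C(=O)O1 | intermediate
18 | O-trifluoroacetyl derivative of the target | O=C(O)C[C@@H](OC(=O)C(F)(F)F)C(=O)OCCCCCCCCCC[C@H](C(=O)O)[C@]1(C(=O)O)CCC(=O)O1 | intermediate
19 | (S)-2-[(S)-1-carboxy-11-{[(R)-3-carboxy-2-hydroxypropanoyl]oxy}undecyl]-5-oxooxolane-2-carboxylic acid | O=C(O)C[C@@H](O)C(=O)OCCCCCCCCCC[C@H](C(=O)O)[C@]1(C(=O)O)CCC(=O)O1 | target

Total steps: 10. Longest linear sequence: 8 steps (1, 3, 4, 5, 6, 7, 8, 10) from 10-bromodecan-1-ol.

**Steps most likely to fail**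

1. Step 5. At risk are the facial selectivity of the closure on the planar cation and loss of the C3 proton from that cation, which would erase the first stereocentre. The fallback runs from 8 back to 10 and makes the two bonds one after the other by polar chemistry.
   - Dimethyldioxirane (acetone, 0 °C) should epoxidise 8 from the face opposite the C3 chain to the spiro-epoxide F1.
   - Sodium dimethyl malonate (NaH, THF, reflux) should open it at the CH2 carbon, and the tertiary alkoxide should close on one ester group to the alpha-methoxycarbonyl lactone F2.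
   - Krapcho demethoxycarbonylation (LiCl, wet DMSO, 140 °C) then leads to 10.

2. Step 6. The silyl ether could be lost during the long exposure to the acidic oxidising medium, followed by over-oxidation of the chain end. The fallback runs from 10 back to 11 and carries the chain end through the burn-off as an acetate, which RuO4 leaves alone.
   - Bu4NF/AcOH (THF) should free the chain alcohol F3.
   - Ac2O/pyridine should give the chain acetate F4.
   - RuCl3·xH2O/NaIO4 should burn off the arene to the bis-lactone acetate F5.
   - Aqueous NaOH followed by HCl and azeotropic drying (cat. TsOH, toluene) should remove the acetate and reclose both lactones to the hydroxy bis-lactone F6.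
   - TIPSCl/imidazole then returns to 11.

3. Step 4. The palladium hydride could re-add and move the exocyclic alkene into the ring, which would destroy the C3 stereocentre. The fallback runs from 7 back to 8 and closes the ring on an alkyne, so no beta-hydride elimination takes place.
   - Ozonolysis (O3, CH2Cl2, −78 °C; PPh3) should give the alpha-branched aldehyde F7.
   - Ohira–Bestmann homologation (dimethyl (1-diazo-2-oxopropyl)phosphonate, K2CO3, MeOH, 0 °C) should give the terminal alkyne F8.
   - Reductive cyclisation (Pd(OAc)2, PPh3, HCO2Na, DMF, 60 °C) should give 8 by 6-exo-dig carbopalladation and formate reduction of the vinylpalladium species.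

Further compounds
F1 | step 5 | (3R,4S)-3-{10-[(triisopropylsilyl)oxy]decyl}spiro[chromane-4,2'-oxirane] | CC(C)[Si](OCCCCCCCCCC[C@@H]1COc2ccccc2[C@]13CO3)(C(C)C)C(C)C
F2 | step 5 | methyl (3R,4S)-5'-oxo-3-{10-[(triisopropylsilyl)oxy]decyl}spiro[chromane-4,2'-oxolane]-4'-carboxylate (epimers at C4') | CC(C)[Si](OCCCCCCCCCC[C@@H]1COc2ccccc2[C@]13CC(C(=O)OC)C(=O)O3)(C(C)C)C(C)C
F3 | step 6 | (3R,4S)-3-(10-hydroxydecyl)spiro[chromane-4,2'-oxolan]-5'-one | OCCCCCCCCCC[C@@H]1COc2ccccc2[C@]13CCC(=O)O3
F4 | step 6 | 10-[(3R,4S)-5'-oxospiro[chromane-4,2'-oxolan]-3-yl]decyl acetate | CC(=O)OCCCCCCCCCC[C@@H]1COc2ccccc2[C@]13CCC(=O)O3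
F5 | step 6 | 10-[(5S,9R)-2,6-dioxo-1,7-dioxaspiro[4.4]nonan-9-yl]decyl acetate | CC(=O)OCCCCCCCCCC[C@@H]1COC(=O)[C@]12CCC(=O)O2
F6 | step 6 | (5S,9R)-9-(10-hydroxydecyl)-1,7-dioxaspiro[4.4]nonane-2,6-dione | OCCCCCCCCCC[C@@H]1COC(=O)[C@]12CCC(=O)O2
F7 | step 4 | (R)-2-[(2-bromophenoxy)methyl]-12-[(triisopropylsilyl)oxy]dodecanal | CC(C)[Si](OCCCCCCCCCC[C@H](COc1ccccc1Br)C=O)(C(C)C)C(C)C
F8 | step 4 | (S)-1-bromo-2-({2-ethynyl-12-[(triisopropylsilyl)oxy]dodecyl}oxy)benzene | CC(C)[Si](OCCCCCCCCCC[C@H](COc1ccccc1Br)C#C)(C(C)C)C(C)C
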